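## Retrosynthetic overview

1. Target ⇐ one hydrogenolysis (nine O-benzyl groups and a C8 bromine cap) of the protected robinetinidol-(4α→6)-gallocatechin.
2. Interflavan C4–C6 bond ⇐ Friedel–Crafts opening of the 3,4-epoxide of the upper (S)-flav-3-ene by the C8-brominated gallocatechin unit (sets upper C3 and C4).
3. Lower unit ⇐ C8 bromination ⇐ hydroboration–oxidation of the lower (S)-flav-3-ene (sets lower C3).
4. Both flav-3-enes ⇐ chiral Brønsted acid-catalysed enantioconvergent cyclodehydration of racemic 2'-hydroxychalcone-derived allylic alcohols (closes ring C and sets C2 of each unit) ⇐ NaBH4 reduction ⇐ Claisen–Schmidt chalcones from two benzylated 2-hydroxyacetophenones and 3,4,5-tris(benzyloxy)benzaldehyde.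
5. Ring order: lower ring C, upper ring C, then the interflavan bond; deprotection last.

Assumption: the sense of induction of the new step is to be checked on the first run, and whichever enantiomer of the acid delivers the (S)-flavene is used; carbinols 4 and 10 are racemic and their transient stereocentre is erased on ionisation.

## Route

Step 1
Reactants: 1 1-[2,4-bis(benzyloxy)-6-hydroxyphenyl]ethan-1-one; 2 3,4,5-tris(benzyloxy)benzaldehyde
Product: 3 lower (E)-2'-hydroxychalcone
Conditions: KOH (50% aq.), EtOH/THF, rt, 24 h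
Reagents that add atoms: none
Why: Claisen–Schmidt aldol condensation, in which the acetophenone enolate adds to the non-enolisable aldehyde and E1cB dehydration gives the conjugated (E)-enone.

Step 2
Reactants: 3 lower (E)-2'-hydroxychalcone
Product: 4 lower racemic allylic alcohol
Conditions: NaBH4, THF/EtOH, 0 °C; NaH2PO4/Na2HPO4 buffer (pH 7) work-up, crude used at once
Reagents that add atoms: none
Why: 1,2-reduction of the 2'-hydroxychalcone carbonyl by NaBH4 (the phenoxide-deactivated enone resists conjugate reduction) gives the racemic carbinol, whose stereocentre is destroyed in step 3.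

Step 3
Reactants: 4 lower racemic allylic alcohol
Product: 5 lower (S)-flav-3-ene
Conditions: 3,3'-bis(2,4,6-triisopropylphenyl)-H8-BINOL N-triflylphosphoramide (5 mol%, enantiomer giving (S)-5), 5 Å MS, toluene/CH2Cl2 (4:1), −78 °C, dark; Et3N quench
Reagents that add atoms: none
Why: Proposed new method: the chiral N-triflylphosphoramide ionises the ortho-hydroxy, benzylic/allylic carbinol to a 1,3-diarylallyl cation (protonated vinylogous ortho-quinone methide) held as a hydrogen-bonded contact ion pair, which erases the racemic carbinol centre, and the phenol oxygen then closes onto the B-ring terminus (oxa-6π/intramolecular allylic etherification) inside the chiral anion pocket, so that both enantiomers of 4 converge on (S)-5 and C2 is set by the catalyst; closest known reaction type: chiral Brønsted acid contact-ion-pair allylic etherification of tertiary allylic alcohols to 2,2-disubstituted 2H-chromenes and chiral phosphoric acid additions to ortho-quinone methides, neither shown for secondary 1,3-diaryl carbinols or 2-aryl-2H-chromenes.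

Step 4
Reactants: 5 lower (S)-flav-3-ene
Product: 6 penta-O-benzyl-(+)-gallocatechin
Conditions: BH3·THF, THF, 0 °C → rt; then NaOH (3 M aq.), H2O2 (30%), 0 °C
Reagents that add atoms: hydrogen peroxide, OO
Why: Brown hydroboration–oxidation, in which boron adds to C3 (hydrogen to the aryl-stabilised C4) on the face anti to the C2 aryl group and is replaced by OH with retention, giving the 2,3-trans (2R,3S) flavan-3-ol.

Step 5
Reactants: 6 penta-O-benzyl-(+)-gallocatechin
Product: 7 8-bromo-penta-O-benzyl-(+)-gallocatechin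
Conditions: NBS (1.0 equiv), CH2Cl2, −78 → −20 °C
Reagents that add atoms: N-bromosuccinimide, O=C1CCC(=O)N1Br
Why: electrophilic aromatic bromination at C8, the most nucleophilic and least hindered position of the 5,7-dioxygenated ring A, which leaves C6 as the only nucleophilic arene carbon.

Step 6
Reactants: 8 1-[4-(benzyloxy)-2-hydroxyphenyl]ethan-1-one; 2 3,4,5-tris(benzyloxy)benzaldehyde
Product: 9 upper (E)-2'-hydroxychalcone
Conditions: KOH (50% aq.), EtOH/THF, rt, 24 h
Reagents that add atoms: none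
Why: Claisen–Schmidt aldol condensation followed by E1cB dehydration to the (E)-enone, as in step 1.

Step 7
Reactants: 9 upper (E)-2'-hydroxychalcone
Product: 10 upper racemic allylic alcohol
Conditions: NaBH4, THF/EtOH, 0 °C; NaH2PO4/Na2HPO4 buffer (pH 7) work-up, crude used at once
Reagents that add atoms: none
Why: 1,2-reduction of the chelated 2'-hydroxychalcone carbonyl by NaBH4, as in step 2, giving a racemic carbinol that is ionised in step 8.

Step 8
Reactants: 10 upper racemic allylic alcohol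
Product: 11 upper (S)-flav-3-ene
Conditions: 3,3'-bis(2,4,6-triisopropylphenyl)-H8-BINOL N-triflylphosphoramide (5 mol%, enantiomer giving (S)-11), 5 Å MS, toluene/CH2Cl2 (4:1), −60 °C, dark; Et3N quench
Reagents that add atoms: none
Why: Proposed new method: acid-induced loss of water from 10 gives the achiral 1,3-diarylallyl cation/vinylogous ortho-quinone methide paired with the chiral phosphoramide anion, and C–O bond formation at the B-ring terminus within that ion pair (oxa-6π/intramolecular allylic etherification) sets C2 as (S) from both enantiomers of 10; closest known reaction type: chiral Brønsted acid contact-ion-pair intramolecular allylic etherification to 2,2-disubstituted 2H-chromenes and chiral phosphoric acid additions to ortho-quinone methides.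

Step 9
Reactants: 11 upper (S)-flav-3-ene; 7 8-bromo-penta-O-benzyl-(+)-gallocatechin
Product: 13 bromo-capped nona-O-benzyl robinetinidol-(4α→6)-gallocatechin, via flavene oxide 12 (not isolated)
Conditions: DMDO (1.05 equiv, acetone), CH2Cl2, −40 °C; volatiles removed at −30 °C; then 7 (1.5 equiv, excess recovered), CH2Cl2/HFIP (4:1), −40 → 0 °C
Reagents that add atoms: dimethyldioxirane, CC1(C)OO1
Why: substrate-controlled dioxirane epoxidation of the C3=C4 bond anti to the C2 aryl group sets C3, and Friedel–Crafts arylation (arene opening of the 7-benzyloxy-activated benzylic epoxide in HFIP) at C4 anti to the C3 oxygen sets the 3,4-trans (4α) centre, while the C8 bromine of 7 forces bond formation at C6.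

Step 10
Reactants: 13 bromo-capped nona-O-benzyl robinetinidol-(4α→6)-gallocatechin
Product: 14 robinetinidol-(4α→6)-gallocatechin
Conditions: H2 (1 atm), Pd(OH)2/C, THF/MeOH/H2O (20:1:1), rt
Reagents that add atoms: none
Why: catalytic hydrogenolysis over Pd(OH)2/C cleaves the nine benzyl ethers and the aryl C–Br bond in one operation without touching the stereocentres, the ring C ether bonds or the acid-stable 5-deoxy interflavan bond.

## Compound list

1 | 1-[2,4-bis(benzyloxy)-6-hydroxyphenyl]ethan-1-one | CC(=O)c1c(O)cc(OCc2ccccc2)cc1OCc2ccccc2 | starting material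
2 | 3,4,5-tris(benzyloxy)benzaldehyde | O=Cc1cc(OCc2ccccc2)c(OCc2ccccc2)c(OCc2ccccc2)c1 | starting material
3 | (2E)-1-[2,4-bis(benzyloxy)-6-hydroxyphenyl]-3-[3,4,5-tris(benzyloxy)phenyl]prop-2-en-1-one | O=C(/C=C/c1cc(OCc2ccccc2)c(OCc2ccccc2)c(OCc2ccccc2)c1)c1c(O)cc(OCc2ccccc2)cc1OCc2ccccc2 | intermediate
4 | (2E)-1-[2,4-bis(benzyloxy)-6-hydroxyphenyl]-3-[3,4,5-tris(benzyloxy)phenyl]prop-2-en-1-ol, racemic | OC(/C=C/c1cc(OCc2ccccc2)c(OCc2ccccc2)c(OCc2ccccc2)c1)c1c(O)cc(OCc2ccccc2)cc1OCc2ccccc2 | intermediate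
5 | (2S)-5,7-bis(benzyloxy)-2-[3,4,5-tris(benzyloxy)phenyl]-2H-chromene | c1(OCc2ccccc2)cc(OCc2ccccc2)c2C=C[C@@H](c3cc(OCc4ccccc4)c(OCc4ccccc4)c(OCc4ccccc4)c3)Oc2c1 | intermediate
6 | (2R,3S)-5,7-bis(benzyloxy)-2-[3,4,5-tris(benzyloxy)phenyl]-3,4-dihydro-2H-chromen-3-ol | c1(OCc2ccccc2)cc(OCc2ccccc2)c2C[C@H](O)[C@@H](c3cc(OCc4ccccc4)c(OCc4ccccc4)c(OCc4ccccc4)c3)Oc2c1 | intermediate
7 | (2R,3S)-5,7-bis(benzyloxy)-8-bromo-2-[3,4,5-tris(benzyloxy)phenyl]-3,4-dihydro-2H-chromen-3-ol | c1(OCc2ccccc2)cc(OCc2ccccc2)c2C[C@H](O)[C@@H](c3cc(OCc4ccccc4)c(OCc4ccccc4)c(OCc4ccccc4)c3)Oc2c1Br | intermediate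
8 | 1-[4-(benzyloxy)-2-hydroxyphenyl]ethan-1-one | CC(=O)c1ccc(OCc2ccccc2)cc1O | starting material
9 | (2E)-1-[4-(benzyloxy)-2-hydroxyphenyl]-3-[3,4,5-tris(benzyloxy)phenyl]prop-2-en-1-one | O=C(/C=C/c1cc(OCc2ccccc2)c(OCc2ccccc2)c(OCc2ccccc2)c1)c1ccc(OCc2ccccc2)cc1O | intermediate
10 | (2E)-1-[4-(benzyloxy)-2-hydroxyphenyl]-3-[3,4,5-tris(benzyloxy)phenyl]prop-2-en-1-ol, racemic | OC(/C=C/c1cc(OCc2ccccc2)c(OCc2ccccc2)c(OCc2ccccc2)c1)c1ccc(OCc2ccccc2)cc1O | intermediate
11 | (2S)-7-(benzyloxy)-2-[3,4,5-tris(benzyloxy)phenyl]-2H-chromene | c1(OCc2ccccc2)ccc2C=C[C@@H](c3cc(OCc4ccccc4)c(OCc4ccccc4)c(OCc4ccccc4)c3)Oc2c1 | intermediate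
12 | (2R,3S,4S)-7-(benzyloxy)-3,4-epoxy-2-[3,4,5-tris(benzyloxy)phenyl]-3,4-dihydro-2H-chromene (flavan numbering) | c1(OCc2ccccc2)ccc2c(c1)O[C@H](c1cc(OCc3ccccc3)c(OCc3ccccc3)c(OCc3ccccc3)c1)[C@H]1O[C@@H]21 | intermediate (not isolated)
13 | (2R,3S,4S)-7-(benzyloxy)-4-{(2R,3S)-5,7-bis(benzyloxy)-8-bromo-3-hydroxy-2-[3,4,5-tris(benzyloxy)phenyl]-3,4-dihydro-2H-chromen-6-yl}-2-[3,4,5-tris(benzyloxy)phenyl]-3,4-dihydro-2H-chromen-3-ol | c3ccccc3COc1ccc2c(c1)O[C@H](c1cc(OCc3ccccc3)c(OCc3ccccc3)c(OCc3ccccc3)c1)[C@@H](O)[C@@H]2c1c(OCc3ccccc3)c(Br)c2c(c1OCc3ccccc3)C[C@H](O)[C@@H](c1cc(OCc3ccccc3)c(OCc3ccccc3)c(OCc3ccccc3)c1)O2 | intermediate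
14 | robinetinidol-(4α→6)-gallocatechin; (2R,3S,4S)-4-[(2R,3S)-3,5,7-trihydroxy-2-(3,4,5-trihydroxyphenyl)-3,4-dihydro-2H-chromen-6-yl]-2-(3,4,5-trihydroxyphenyl)-3,4-dihydro-2H-chromene-3,7-diol | Oc1ccc2c(c1)O[C@H](c1cc(O)c(O)c(O)c1)[C@@H](O)[C@@H]2c1c(O)cc2c(c1O)C[C@H](O)[C@@H](c1cc(O)c(O)c(O)c1)O2 | target

## Step count and risks

Total step count: 10. Longest linear sequence: 7 (steps 1, 2, 3, 4, 5, 9, 10).

The three steps most likely to fail:

**Step 3 (new cyclodehydration, lower unit).** The trioxygenated carbinol 4 may cyclise without the catalyst and give racemic flavene. The product may racemise by acid re-ionisation. The level and sense of induction are unknown. Partial erosion can be repaired by recrystallising 6 or 7. Fallback with known chemistry, setting out from 3 and coming back at 6: chalcone 3 is treated with ClCO2Et/Et3N (THF, 0 °C) to give the aryl ethyl carbonate F1, which is reduced in the same flask with NaBH4/H2O to the (E)-2-cinnamylphenol F2. TBSCl/imidazole (DMF) gives the silyl ether F3. Shi epoxidation with the L-fructose-derived ketone (1,2:4,5-di-O-isopropylidene-L-erythro-2,3-hexodiulo-2,6-pyranose, 30 mol%; KHSO5 as 2KHSO5·KHSO4·K2SO4, K2CO3, MeCN/dimethoxymethane/aqueous Na2B4O7 buffer, 0 °C) gives the (2S,3S)-silyloxy epoxide F4. Bu4NF/AcOH (THF, 0 °C) releases the phenol epoxide F5, which is not isolated, and camphorsulfonic acid (CH2Cl2, 0 °C) closes ring C by 6-endo opening at the benzylic carbon with inversion to give 6.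

**Step 8 (new cyclodehydration, upper unit).** Carbinol 10 ionises less readily than 4, so a higher temperature may be needed, which loosens the ion pair. Flavene 11 may also disproportionate under acid. A minor enantiomer of 11 would be removed at 13 as a separable diastereomer.

**Step 9 (epoxidation and epoxide arylation).** Epoxide 12 may rearrange to the flavan-3-one (Meinwald), self-condense through its own ring A, or react sluggishly with the hindered C6 of 7. Fallback setting out from 11 and coming back at 13: epoxide 12, formed as in step 9, is quenched at −40 °C with MeOH containing pyridinium p-toluenesulfonate (1 mol%) to give the isolable trans-4-methoxyflavan-3-ol F6. After chromatography, F6 is coupled with 7 under TMSOTf (CH2Cl2, −78 °C), the classical Lewis acid interflavan coupling of a 4-alkoxyflavan-3-ol, to give 13.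

## Further compounds

F1 | step 3 | 3,5-bis(benzyloxy)-2-{(2E)-3-[3,4,5-tris(benzyloxy)phenyl]prop-2-enoyl}phenyl ethyl carbonate | CCOC(=O)Oc1cc(OCc2ccccc2)cc(OCc2ccccc2)c1C(=O)/C=C/c1cc(OCc2ccccc2)c(OCc2ccccc2)c(OCc2ccccc2)c1
F2 | step 3 | 3,5-bis(benzyloxy)-2-{(2E)-3-[3,4,5-tris(benzyloxy)phenyl]prop-2-en-1-yl}phenol | Oc1cc(OCc2ccccc2)cc(OCc2ccccc2)c1C/C=C/c1cc(OCc2ccccc2)c(OCc2ccccc2)c(OCc2ccccc2)c1
F3 | step 3 | (3,5-bis(benzyloxy)-2-{(2E)-3-[3,4,5-tris(benzyloxy)phenyl]prop-2-en-1-yl}phenoxy)(tert-butyl)dimethylsilane | CC(C)(C)[Si](C)(C)Oc1cc(OCc2ccccc2)cc(OCc2ccccc2)c1C/C=C/c1cc(OCc2ccccc2)c(OCc2ccccc2)c(OCc2ccccc2)c1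
F4 | step 3 | (3,5-bis(benzyloxy)-2-{[(2S,3S)-3-(3,4,5-tris(benzyloxy)phenyl)oxiran-2-yl]methyl}phenoxy)(tert-butyl)dimethylsilane | CC(C)(C)[Si](C)(C)Oc1cc(OCc2ccccc2)cc(OCc2ccccc2)c1C[C@@H]1O[C@H]1c1cc(OCc2ccccc2)c(OCc2ccccc2)c(OCc2ccccc2)c1
F5 | step 3 | 3,5-bis(benzyloxy)-2-{[(2S,3S)-3-(3,4,5-tris(benzyloxy)phenyl)oxiran-2-yl]methyl}phenol | Oc1cc(OCc2ccccc2)cc(OCc2ccccc2)c1C[C@@H]1O[C@H]1c1cc(OCc2ccccc2)c(OCc2ccccc2)c(OCc2ccccc2)c1
F6 | step 9 | (2R,3S,4R)-7-(benzyloxy)-4-methoxy-2-[3,4,5-tris(benzyloxy)phenyl]-3,4-dihydro-2H-chromen-3-ol | c1(OCc3ccccc3)ccc2c(c1)O[C@H](c1cc(OCc3ccccc3)c(OCc3ccccc3)c(OCc3ccccc3)c1)[C@@H](O)[C@@H]2OC
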